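## Structural features

The target is a furofuran lignan, a 2,6-diaryl-3,7-dioxabicyclo[3.3.0]octane. Ring A (C7–O–C9'–C8'–C8) and ring B (C7'–O–C9–C8–C8') share the C8–C8' bond and are cis-fused. Four contiguous stereocentres (C7, C8, C8', C7') have the configuration 7R,8S,7'S,8'R. C8 is fully substituted and carries a tertiary hydroxyl cis to H8'. Both aryl groups sit on the convex face, so the guaiacyl ring on C7 is cis to the C8 hydroxyl and the veratryl ring on C7' is cis to H8'. Fragile points are the two benzylic ether carbons with electron-rich arenes (ionisation and epimerisation in acid, C–O hydrogenolysis), the free phenol (oxidation), and the tertiary alcohol next to benzylic C7 (pinacol-type shifts once C7 ionises). The real difficulty is the oxygenated quaternary carbon C8 between two stereocentres, in a molecule whose two halves differ only by OH/H at the bridgeheads and OH/OMe on the arenes. The key step uses the fact that C8 is bonded to a hydroxyl, to the aryl carbinol carbon C7 and to two ring B atoms (C9, C8'). That is the pattern left when the ketone carbon of a six-membered α-ketol captures a ring bond from the adjacent carbinol carbon, which then leaves the ring as an aryl ketone; ring B is therefore the contraction product of an oxan-3-one that contained C7.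

## Logic of the disconnections

22 from 21: the phenol O–benzyl bond is cut. The phenol stays masked throughout because a free phenol would interfere with the alcohol oxidation, the sulfonylation and the basic steps. The forward hydrogenolysis must spare the benzylic C–O bonds of the bicycle.

21 from 19 (through 20): the O–C9' bond of ring A is cut. It is made by displacement at a primary carbon, so the C7–O bond is never broken and C7 keeps its configuration; one ring and no stereocentre are lost. The forward step needs selective activation of the primary hydroxyl and the cis relation of the C7 arm and C9' on ring B, which comes from 16.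

19 from 18, 17 and 16: the C7–H bond is cut, leading back to the aryl ketone. A chelate between the C8 hydroxyl and the C7 carbonyl would expose the face next to C9 and give the 7S epimer. The non-chelated Felkin–Anh arrangement, with hydride anti to the C8–O bond and the aryl turned away from the C9' arm, gives 7R. Hence the C8 oxygen is silylated (17) before reduction (18), and both silyl groups are removed together (19).

16 from 13 (key): C8–C8' is cut and C7–C8' re-joined. The quaternary carbinol becomes the carbonyl carbon of a six-membered ring and C7 becomes a tertiary benzylic alcohol. The five-membered ring with its hard stereocentre is traced to an oxanone whose stereocentres can be made by standard reactions. The forward step demands that C8', not the aryl group, migrates, and that it is stopped under kinetic control.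

13 from 12 and 11: the C8 carbonyl comes from a secondary alcohol, and the C7–O and C8–O bonds come from the C7=C8 alkene. The C7 configuration matters only for the conformation of 13 and is erased in the key step. The oxidation must not cleave the glycol.

11 from 9 and 10: the C7–aryl bond is cut. This is the one convergent junction and brings in the guaiacyl half already protected.

9 from 7: the enol triflate is traced to the enone by adding hydride at C9 and trapping the C7 enolate oxygen. The enolate must form only toward C8 so that C8' is untouched.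

7 from 6 and 4: the O–Si bond and then the C8'–C9' bond are cut (aldol with formaldehyde). The new arm must enter trans to the veratryl group.

4 from 1 and 2: the C7'–C8' and O–C9 bonds are cut. A catalytic asymmetric cyclocondensation sets C7', the only stereocentre not derived from substrate control.

## Other disconnections considered

Alternative 1: The cut is C7–C8 and C8'–C9', with the ring A oxygen inserted afterwards. In the forward sense arylketene A3 adds across the C8=C8' bond of ring B silyl enol ether A2 to give the cis-fused 3-silyloxycyclobutanone A1. Baeyer–Villiger oxidation with migration of benzylic C7 then gives ring A lactone A4, whose carbonyl is reduced to CH2.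
- In its favour: one step makes two C–C bonds and the C7, C8 and C8' stereocentres, the ring fusion is cis by necessity, and the C8 oxygen is present from the start.
- Against it: making A2 needs enolisation toward C8' rather than the more acidic α-alkoxy position C9. Monosubstituted arylketenes dimerise readily and usually place the larger substituent on the concave face, so the exo aryl of A1 would probably need a later epimerisation next to the ketone. The Baeyer–Villiger step must choose between two secondary carbons in the presence of electron-rich arenes. The lactone carbonyl must then be removed without touching benzylic C–O bonds.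
- Comparison: on structure it is the better plan, because A1 already holds C7 whereas the chosen route needs a separate ketone reduction. On mechanism it is also better in one respect, since a cycloaddition cannot revert as a 1,2-shift can. It is weaker on regiocontrol (enolisation, oxygen insertion) and about equal on step count once A2 is made enantioenriched.

Alternative 2: The cut is C8–C8' and the C7'–aryl bond. Boronic acid A7 transfers its aryl group to monovalent rhodium (for example from [Rh(OH)(cod)]2 with a chiral diene or bisphosphine). Syn-addition across the terminal alkyne of alkynyl ketone A6 and addition of the resulting C8'–Rh bond to the C8 ketone give A5: ring A with the tertiary alcohol and an exocyclic veratrylidene.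
- In its favour: it is convergent and catalytic, forms the same C8–C8' bond as the chosen plan together with ring A, and needs no separate step to set C7.
- Against it: terminal alkynes are poor partners for arylrhodation (alkynyl–metal formation, oligomerisation). The C7 stereocentre of A6 is α to a ketone, benzylic and oxygen-bearing, so it may epimerise under basic aqueous conditions. The cis relation of the C7 aryl and the new C8 hydroxyl rests on 1,2-induction. Ring B must still be closed by adding the C9 oxygen across the C8'=C7' styrene, which sets C7' and C8' late and with little control over the aryl orientation.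
- Comparison: it is better on step count and convergence and equal in the bond it builds at C8. It is weaker on configurational security, since the chosen route fixes C7' and C8' early by reliable reactions.

Alternative 3: The cut is C8–C9 and C7'–C8'. Fluoride (CsF) induces 1,3-elimination from α-chloro silylmethyl ether A10 to carbonyl ylide A11, which adds across C8=C8' of boryl butenolide A9 to give A8. Oxidation of the C–B bond with retention, reduction of the lactone carbonyl and debenzylation would follow.
- In its favour: ring B and the C7', C8' and C8 stereocentres form in one concerted step, anti to the C7 aryl, and the boron is a stereospecific hydroxyl surrogate. It is the shortest of the plans.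
- Against it: the boron-bearing carbon is hindered and the regiochemistry is not secured. The exo/endo placement of the veratryl group is weakly controlled. A10 is hydrolytically labile. The C7 hydrogen of A9 is γ-acidic, so fluoride or base may racemise it.
- Comparison: it is better on step count and on the number of stereocentres made at once. It raises two selectivity questions (regiochemistry, exo/endo) where the chosen plan raises one (which group migrates), and its absolute configuration is less secure.

Key step: step 8

Remark (assumption): lignan locants are used for all intermediates (C7, C8, C9 guaiacyl half; C7', C8', C9' veratryl half), and the (S)-BINOL titanium catalyst of step 1 is assumed to give the (S)-pyranone; if the sense proves opposite, the (R)-ligand is used.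

Step 1
Reactants: 1 veratraldehyde (3,4-dimethoxybenzaldehyde); 2 (E)-1-methoxy-3-(trimethylsilyloxy)buta-1,3-diene
Product: 4 (S)-2-(3,4-dimethoxyphenyl)-2,3-dihydro-4H-pyran-4-one, via Mukaiyama aldol adduct 3 (not isolated)
Conditions: Ti(OiPr)4 (10 mol %), (S)-BINOL (20 mol %), 4 Å MS, Et2O, −20 °C; then CF3CO2H, CH2Cl2, 0 °C
Reagents that add atoms: none
Why: Catalytic asymmetric hetero-Diels–Alder reaction in its stepwise Mukaiyama aldol–cyclisation form: the chiral tetravalent titanium binaphtholate binds the aldehyde, the diene terminus adds to one enantiotopic face and sets C7', and acid then closes the ring with loss of methoxytrimethylsilane. Enantiomeric purity can be raised by crystallisation of 4 if needed.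

Step 2
Reactants: 4 (S)-2-(3,4-dimethoxyphenyl)-2,3-dihydro-4H-pyran-4-one
Product: 6 (2S,3R)-2-(3,4-dimethoxyphenyl)-3-(hydroxymethyl)-2,3-dihydro-4H-pyran-4-one, via lithium dienolate 5 (not isolated)
Conditions: LiN(iPr)2, THF, −78 °C; CH2O (gas, from cracked paraformaldehyde), −78 °C; AcOH quench at −78 °C
Reagents that add atoms: formaldehyde, C=O
Why: Kinetic deprotonation at the α'-methylene of the vinylogous ester and aldol addition to monomeric formaldehyde. The electrophile should enter anti to the neighbouring aryl group, giving the 2,3-trans product (C8'), which is also the more stable epimer.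

Step 3
Reactants: 6 (2S,3R)-2-(3,4-dimethoxyphenyl)-3-(hydroxymethyl)-2,3-dihydro-4H-pyran-4-one
Product: 7 (2S,3R)-3-[(tert-butyldimethylsilyloxy)methyl]-2-(3,4-dimethoxyphenyl)-2,3-dihydro-4H-pyran-4-one
Conditions: TBSCl, imidazole, DMF, 0 °C → rt
Reagents that add atoms: tert-butyldimethylsilyl chloride, CC(C)(C)[Si](C)(C)Cl
Why: Standard silylation of a primary alcohol. It blocks retro-aldol and dehydration of the β-hydroxy ketone and keeps C9' inert through the basic steps that follow.

Step 4
Reactants: 7 (2S,3R)-3-[(tert-butyldimethylsilyloxy)methyl]-2-(3,4-dimethoxyphenyl)-2,3-dihydro-4H-pyran-4-one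
Product: 9 (2S,3R)-3-[(tert-butyldimethylsilyloxy)methyl]-2-(3,4-dimethoxyphenyl)-3,6-dihydro-2H-pyran-4-yl trifluoromethanesulfonate, via lithium enolate 8 (not isolated)
Conditions: LiBH(s-Bu)3, THF, −78 °C; then PhNTf2, −78 → 0 °C; aq. NH4Cl
Reagents that add atoms: N-phenylbis(trifluoromethanesulfonimide), O=S(=O)(N(c1ccccc1)S(=O)(=O)C(F)(F)F)C(F)(F)F
Why: Conjugate reduction of the β-alkoxy enone gives one regiodefined enolate (C7=C8), which is O-sulfonylated in the same flask (reductive enol triflation). C8' is untouched because the enolate lies on the other side of the carbonyl.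

Step 5
Reactants: 9 (2S,3R)-3-[(tert-butyldimethylsilyloxy)methyl]-2-(3,4-dimethoxyphenyl)-3,6-dihydro-2H-pyran-4-yl trifluoromethanesulfonate; 10 4-benzyloxy-3-methoxyphenylboronic acid
Product: 11 tert-butyl{[(2S,3R)-4-[4-(benzyloxy)-3-methoxyphenyl]-2-(3,4-dimethoxyphenyl)-3,6-dihydro-2H-pyran-3-yl]methoxy}dimethylsilane
Conditions: Pd(PPh3)4 (5 mol %), K3PO4, dioxane–H2O, 70 °C
Reagents that add atoms: none
Why: Suzuki–Miyaura coupling of an alkenyl triflate with an arylboronic acid under zerovalent palladium catalysis forms the C7–aryl bond with the alkene position retained. The silyl ether and benzyl ether tolerate the mild aqueous base.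

Step 6
Reactants: 11 tert-butyl{[(2S,3R)-4-[4-(benzyloxy)-3-methoxyphenyl]-2-(3,4-dimethoxyphenyl)-3,6-dihydro-2H-pyran-3-yl]methoxy}dimethylsilane
Product: 12 (3R,4R,5R,6S)-4-[4-(benzyloxy)-3-methoxyphenyl]-5-[(tert-butyldimethylsilyloxy)methyl]-6-(3,4-dimethoxyphenyl)oxane-3,4-diol (both hydroxyls trans to the C9' arm)
Conditions: OsO4 (5 mol %), N-methylmorpholine N-oxide, acetone–H2O, rt
Reagents that add atoms: N-methylmorpholine N-oxide, C[N+]1([O-])CCOCC1; water, O (the two oxygens pass through catalytic OsO4)
Why: Catalytic syn-dihydroxylation of the trisubstituted styrenyl alkene. A(1,2) strain with the C7 aryl pushes the adjacent silyloxymethyl group pseudoaxial, so OsO4 should add to the opposite face. The C7 configuration set here serves only to fix the conformation of 13 and is erased in step 8.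

Step 7
Reactants: 12 (3R,4R,5R,6S)-4-[4-(benzyloxy)-3-methoxyphenyl]-5-[(tert-butyldimethylsilyloxy)methyl]-6-(3,4-dimethoxyphenyl)oxane-3,4-diol
Product: 13 (4R,5R,6S)-4-[4-(benzyloxy)-3-methoxyphenyl]-5-[(tert-butyldimethylsilyloxy)methyl]-6-(3,4-dimethoxyphenyl)-4-hydroxyoxan-3-one
Conditions: SO3·pyridine, DMSO, iPr2NEt, CH2Cl2, 0 °C
Reagents that add atoms: none
Why: Parikh–Doering oxidation of the secondary alcohol; the tertiary benzylic alcohol cannot be oxidised. Activated DMSO avoids the glycol cleavage that periodinane or lead reagents could cause and is mild enough not to trigger a ketol shift.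

Step 8
Reactants: 13 (4R,5R,6S)-4-[4-(benzyloxy)-3-methoxyphenyl]-5-[(tert-butyldimethylsilyloxy)methyl]-6-(3,4-dimethoxyphenyl)-4-hydroxyoxan-3-one
Product: 16 [4-(benzyloxy)-3-methoxyphenyl]{(3S,4R,5S)-4-[(tert-butyldimethylsilyloxy)methyl]-5-(3,4-dimethoxyphenyl)-3-hydroxyoxolan-3-yl}methanone, via potassium alkoxide 14 (not isolated), via rearranged potassium alkoxide 15 (not isolated)
Conditions: KOtBu (1.1 equiv), toluene–THF, −20 → 0 °C; AcOH quench at −20 °C
Reagents that add atoms: none
Why: KOtBu converts the tertiary C7 hydroxyl into alkoxide 14, whose C7–C8' ring bond shifts suprafacially with its electron pair to the adjacent ketone carbon C8 while C7–O− becomes the aryl ketone, giving alkoxide 15, which is protonated by the cold acid quench. The closest known reaction type is the base-promoted α-ketol (acyloin) rearrangement of cyclic tertiary α-hydroxy ketones with ring contraction. Ring B is not closed end to end: it arises by contraction of the oxanone, the C8–C8' bond forming through a three-centre 1,2-shift transition state as C7–C8' breaks. C8' migrates with retention, and the only new stereocentre, C8, is set by the chair of 14 in which the veratryl and silyloxymethyl groups are equatorial: there the C7 alkoxide is equatorial and eclipses C8=O (bridged by K+), and C8' lies over the carbonyl face that puts the new C8 oxygen cis to H8' and the aroyl group cis to the C9' arm. The shift should be driven by conjugation of the new ketone with the 4-alkoxyaryl ring, by loss of the α-alkoxy ketone and by release of the axial C7 aryl group of 13. The selectivity needed is migration of C8' in preference to that axial aryl group, which is also aligned with the carbonyl; the alkoxide manifold is chosen because the migrating carbon then bears carbanion character, which the electron-rich arene supports poorly, and because only the C8' shift builds aryl–ketone conjugation in the transition state. A Lewis acid would instead favour aryl migration, and Al(OiPr)3 could also reduce the new ketone by hydride transfer, so neither is used. Low temperature, a small excess of base and the acid quench keep the step under kinetic control, because a retro-shift through the ring-flipped conformer or through the aryl-shifted ketol would lead to the C8 epimer.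

Step 9
Reactants: 16 [4-(benzyloxy)-3-methoxyphenyl]{(3S,4R,5S)-4-[(tert-butyldimethylsilyloxy)methyl]-5-(3,4-dimethoxyphenyl)-3-hydroxyoxolan-3-yl}methanone
Product: 17 [4-(benzyloxy)-3-methoxyphenyl]{(3S,4R,5S)-4-[(tert-butyldimethylsilyloxy)methyl]-5-(3,4-dimethoxyphenyl)-3-(triethylsilyloxy)oxolan-3-yl}methanone
Conditions: Et3SiOTf, 2,6-lutidine, CH2Cl2, −78 → 0 °C
Reagents that add atoms: triethylsilyl trifluoromethanesulfonate, CC[Si](CC)(CC)OS(=O)(=O)C(F)(F)F
Why: Silyl triflate silylation of a hindered tertiary alcohol; the ketone has no α-hydrogen and cannot form an enol ether. The silyl ether removes the chelating hydroxyl and ends any possibility of a retro-shift.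

Step 10
Reactants: 17 [4-(benzyloxy)-3-methoxyphenyl]{(3S,4R,5S)-4-[(tert-butyldimethylsilyloxy)methyl]-5-(3,4-dimethoxyphenyl)-3-(triethylsilyloxy)oxolan-3-yl}methanone
Product: 18 (R)-[4-(benzyloxy)-3-methoxyphenyl]{(3S,4R,5S)-4-[(tert-butyldimethylsilyloxy)methyl]-5-(3,4-dimethoxyphenyl)-3-(triethylsilyloxy)oxolan-3-yl}methanol
Conditions: LiBH(s-Bu)3, THF, −78 → −40 °C; aq. NH4Cl
Reagents that add atoms: none
Why: Felkin–Anh (non-chelation) reduction: with the C8–OSiEt3 bond perpendicular to the carbonyl and the aryl group turned away from the cis C9' arm, hydride attacks anti to the silyloxy group and should give the 7R alcohol. A chelate-controlled reduction of the free ketol (for example with Zn(BH4)2) would deliver hydride from the C9 side of the chelate and give the 7S epimer, so it is avoided. A 1,2-silyl shift to the new alkoxide would be harmless because both silyl groups are removed next.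

Step 11
Reactants: 18 (R)-[4-(benzyloxy)-3-methoxyphenyl]{(3S,4R,5S)-4-[(tert-butyldimethylsilyloxy)methyl]-5-(3,4-dimethoxyphenyl)-3-(triethylsilyloxy)oxolan-3-yl}methanol
Product: 19 (3S,4R,5S)-3-{(R)-[4-(benzyloxy)-3-methoxyphenyl](hydroxy)methyl}-5-(3,4-dimethoxyphenyl)-4-(hydroxymethyl)oxolan-3-ol
Conditions: Bu4NF, THF, 0 °C → rt
Reagents that add atoms: none
Why: Fluoride cleaves both silyl ethers in one operation; no stereocentre is affected and the benzyl ether is inert.

Step 12
Reactants: 19 (3S,4R,5S)-3-{(R)-[4-(benzyloxy)-3-methoxyphenyl](hydroxy)methyl}-5-(3,4-dimethoxyphenyl)-4-(hydroxymethyl)oxolan-3-ol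
Product: 21 (7R,8S,7'S,8'R)-4-benzyloxy-3,3',4'-trimethoxy-7,9':7',9-diepoxylignan-8-ol (4-O-benzyl ether of the target), via primary tosylate 20 (not isolated)
Conditions: TsCl (1.1 equiv), Et3N, DMAP (cat.), CH2Cl2, 0 °C; then NaH, THF, 0 °C → rt
Reagents that add atoms: none
Why: Chemoselective sulfonylation of the primary hydroxyl followed by Williamson etherification: the C7 alkoxide displaces the C9' tosylate in a 5-exo-tet closure, so the C7–O bond is never broken and C7 keeps its configuration. The cis relation of the C7 arm and C9' on ring B makes the ring fusion cis by necessity; attack by the tertiary alkoxide would need a four-membered ring.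

Step 13
Reactants: 21 (7R,8S,7'S,8'R)-4-benzyloxy-3,3',4'-trimethoxy-7,9':7',9-diepoxylignan-8-ol
Product: 22 (7R,8S,7'S,8'R)-3,3',4'-trimethoxy-7,9':7',9-diepoxylignane-4,8-diol (target CNP0141816.1)
Conditions: H2 (1 atm), palladium on carbon (10 %), EtOAc, rt
Reagents that add atoms: none
Why: Hydrogenolysis of the aryl benzyl ether under neutral conditions. Phenolic benzyl ethers cleave much faster than the benzylic C–O bonds of the furofuran, so a short reaction in a non-acidic solvent should free the phenol selectively.

Compound list

1 | veratraldehyde | COc1ccc(C=O)cc1OC | starting material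
2 | (E)-1-methoxy-3-(trimethylsilyloxy)buta-1,3-diene | CO/C=C/C(=C)O[Si](C)(C)C | starting material
3 | (S,E)-5-(3,4-dimethoxyphenyl)-1-methoxy-5-(trimethylsilyloxy)pent-1-en-3-one | CO/C=C/C(=O)C[C@H](O[Si](C)(C)C)c1ccc(OC)c(OC)c1 | intermediate (not isolated)
4 | (S)-2-(3,4-dimethoxyphenyl)-2,3-dihydro-4H-pyran-4-one | O=C1C=CO[C@H](c2ccc(OC)c(OC)c2)C1 | intermediate
5 | lithium (S)-2-(3,4-dimethoxyphenyl)-2H-pyran-4-olate | [Li]OC1=C[C@@H](c2ccc(OC)c(OC)c2)OC=C1 | intermediate (not isolated)
6 | (2S,3R)-2-(3,4-dimethoxyphenyl)-3-(hydroxymethyl)-2,3-dihydro-4H-pyran-4-one | O=C1C=CO[C@H](c2ccc(OC)c(OC)c2)[C@H]1CO | intermediate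
7 | (2S,3R)-3-[(tert-butyldimethylsilyloxy)methyl]-2-(3,4-dimethoxyphenyl)-2,3-dihydro-4H-pyran-4-one | O=C1C=CO[C@H](c2ccc(OC)c(OC)c2)[C@H]1CO[Si](C)(C)C(C)(C)C | intermediate
8 | lithium (2S,3R)-3-[(tert-butyldimethylsilyloxy)methyl]-2-(3,4-dimethoxyphenyl)-3,6-dihydro-2H-pyran-4-olate | [Li]OC1=CCO[C@H](c2ccc(OC)c(OC)c2)[C@H]1CO[Si](C)(C)C(C)(C)C | intermediate (not isolated)
9 | (2S,3R)-3-[(tert-butyldimethylsilyloxy)methyl]-2-(3,4-dimethoxyphenyl)-3,6-dihydro-2H-pyran-4-yl trifluoromethanesulfonate | O=S(=O)(OC1=CCO[C@H](c2ccc(OC)c(OC)c2)[C@H]1CO[Si](C)(C)C(C)(C)C)C(F)(F)F | intermediate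
10 | 4-benzyloxy-3-methoxyphenylboronic acid | COc1cc(B(O)O)ccc1OCc1ccccc1 | starting material
11 | tert-butyl{[(2S,3R)-4-[4-(benzyloxy)-3-methoxyphenyl]-2-(3,4-dimethoxyphenyl)-3,6-dihydro-2H-pyran-3-yl]methoxy}dimethylsilane | COc1cc(C2=CCO[C@H](c3ccc(OC)c(OC)c3)[C@H]2CO[Si](C)(C)C(C)(C)C)ccc1OCc1ccccc1 | intermediate
12 | (3R,4R,5R,6S)-4-[4-(benzyloxy)-3-methoxyphenyl]-5-[(tert-butyldimethylsilyloxy)methyl]-6-(3,4-dimethoxyphenyl)oxane-3,4-diol | O[C@@H]1CO[C@H](c2ccc(OC)c(OC)c2)[C@@H](CO[Si](C)(C)C(C)(C)C)[C@@]1(O)c1ccc(OCc2ccccc2)c(OC)c1 | intermediate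
13 | (4R,5R,6S)-4-[4-(benzyloxy)-3-methoxyphenyl]-5-[(tert-butyldimethylsilyloxy)methyl]-6-(3,4-dimethoxyphenyl)-4-hydroxyoxan-3-one | O=C1CO[C@H](c2ccc(OC)c(OC)c2)[C@@H](CO[Si](C)(C)C(C)(C)C)[C@@]1(O)c1ccc(OCc2ccccc2)c(OC)c1 | intermediate (key-step precursor)
14 | potassium alkoxide of 13 | O=C1CO[C@H](c2ccc(OC)c(OC)c2)[C@@H](CO[Si](C)(C)C(C)(C)C)[C@@]1([O-])c1ccc(OCc2ccccc2)c(OC)c1.[K+] | intermediate (not isolated)
15 | potassium alkoxide of 16 | O=C(c1ccc(OCc2ccccc2)c(OC)c1)[C@@]1([O-])CO[C@H](c2ccc(OC)c(OC)c2)[C@H]1CO[Si](C)(C)C(C)(C)C.[K+] | intermediate (not isolated)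
16 | [4-(benzyloxy)-3-methoxyphenyl]{(3S,4R,5S)-4-[(tert-butyldimethylsilyloxy)methyl]-5-(3,4-dimethoxyphenyl)-3-hydroxyoxolan-3-yl}methanone | O=C(c1ccc(OCc2ccccc2)c(OC)c1)[C@@]1(O)CO[C@H](c2ccc(OC)c(OC)c2)[C@H]1CO[Si](C)(C)C(C)(C)C | intermediate (key-step product)
17 | [4-(benzyloxy)-3-methoxyphenyl]{(3S,4R,5S)-4-[(tert-butyldimethylsilyloxy)methyl]-5-(3,4-dimethoxyphenyl)-3-(triethylsilyloxy)oxolan-3-yl}methanone | O=C(c1ccc(OCc2ccccc2)c(OC)c1)[C@@]1(O[Si](CC)(CC)CC)CO[C@H](c2ccc(OC)c(OC)c2)[C@H]1CO[Si](C)(C)C(C)(C)C | intermediate
18 | (R)-[4-(benzyloxy)-3-methoxyphenyl]{(3S,4R,5S)-4-[(tert-butyldimethylsilyloxy)methyl]-5-(3,4-dimethoxyphenyl)-3-(triethylsilyloxy)oxolan-3-yl}methanol | O[C@H](c1ccc(OCc2ccccc2)c(OC)c1)[C@@]1(O[Si](CC)(CC)CC)CO[C@H](c2ccc(OC)c(OC)c2)[C@H]1CO[Si](C)(C)C(C)(C)C | intermediate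
19 | (3S,4R,5S)-3-{(R)-[4-(benzyloxy)-3-methoxyphenyl](hydroxy)methyl}-5-(3,4-dimethoxyphenyl)-4-(hydroxymethyl)oxolan-3-ol | O[C@H](c1ccc(OCc2ccccc2)c(OC)c1)[C@@]1(O)CO[C@H](c2ccc(OC)c(OC)c2)[C@H]1CO | intermediate
20 | primary p-toluenesulfonate of 19 | O[C@H](c1ccc(OCc2ccccc2)c(OC)c1)[C@@]1(O)CO[C@H](c2ccc(OC)c(OC)c2)[C@H]1COS(=O)(=O)c1ccc(C)cc1 | intermediate (not isolated)
21 | (7R,8S,7'S,8'R)-4-benzyloxy-3,3',4'-trimethoxy-7,9':7',9-diepoxylignan-8-ol | COc1cc([C@H]2OC[C@@H]3[C@@H](c4ccc(OC)c(OC)c4)OC[C@]23O)ccc1OCc1ccccc1 | intermediate
22 | (7R,8S,7'S,8'R)-3,3',4'-trimethoxy-7,9':7',9-diepoxylignane-4,8-diol | COc1cc([C@H]2OC[C@@H]3[C@@H](c4ccc(OC)c(OC)c4)OC[C@]23O)ccc1O | target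

Total step count: 13. Longest linear sequence: 13 steps (1 and 2 to 22; 10 is purchased and enters at step 5).

Least certain steps

Step 8 (key step). The most likely failure is migration of the axial C7 aryl group in competition with C8'. That would give the transposed ketol, whose own contraction leads to the C8 epimer. The shift may also remain reversible or incomplete if the equilibrium does not lie far enough toward the aryl ketone, or the silyl group may wander to a neighbouring alkoxide. The fallback sets out from 13 and returns at 16. It replaces the reversible ketol shift with an irreversible semipinacol contraction and adds the C8 oxygen afterwards. NaBH4 (MeOH, −20 °C) should reduce the C8 ketone of 13 from the face opposite the axial aryl group to the trans-diol (3S,4R,5R,6S)-4-[4-(benzyloxy)-3-methoxyphenyl]-5-[(tert-butyldimethylsilyloxy)methyl]-6-(3,4-dimethoxyphenyl)oxane-3,4-diol F1, with an equatorial C8 hydroxyl. MsCl and Et3N convert it into the secondary methanesulfonate F2. With KOtBu in THF the C7 alkoxide expels the equatorial sulfonate while the antiperiplanar C7–C8' ring bond migrates; the aryl group is gauche to the leaving group and cannot. This gives the ring-contracted [4-(benzyloxy)-3-methoxyphenyl]{4-[(tert-butyldimethylsilyloxy)methyl]-5-(3,4-dimethoxyphenyl)oxolan-3-yl}methanone F3, which lacks the C8 hydroxyl. Deprotonation of F3 with KN(SiMe3)2 at −78 °C and oxidation of the enolate with 3-phenyl-2-(phenylsulfonyl)oxaziridine, from the face anti to the C9' arm, should then give 16.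

Step 10. The likely failure is poor facial selectivity, or slow reduction, at the hindered aryl ketone next to a quaternary carbon, giving 7S alcohol. The fallback sets out from 17 and returns at 18. It changes from substrate control to catalyst control: Corey–Bakshi–Shibata reduction with BH3·SMe2 and the 2-methyl-oxazaborolidine antipode that delivers hydride to the face giving 7R, with the quaternary C8 as the large group. It makes no new compound (F0).

Step 2. The likely failures are double hydroxymethylation, dehydration of the aldol to the exocyclic enone, or ring opening of the dienolate by β-elimination of the ring oxygen. The fallback sets out from 4 and returns at 6. It moves the C–C bond formation from the lithium enolate to a Lewis-acid manifold: 5 is trapped with Me3SiCl as the silyl dienol ether (S)-[2-(3,4-dimethoxyphenyl)-2H-pyran-4-yloxy]trimethylsilane F4, and F4 undergoes a Mukaiyama aldol reaction with aqueous formaldehyde catalysed by Sc(OTf)3 in THF–water.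

Step 12. The likely failures are sulfonylation and ionisation at the electron-rich benzylic C7 hydroxyl (loss of C7 configuration, or a pinacol-type shift of the neighbouring tertiary carbinol), or elimination of the primary sulfonate. The fallback sets out from 19 and returns at 21. It is a Mitsunobu cyclodehydration (PPh3, diisopropyl azodicarboxylate, THF, 0 °C), which activates the least hindered primary hydroxyl under neutral conditions and lets the C7 hydroxyl close ring A. It makes no new compound (F0).

Further compounds

F1 | step 8 | (3S,4R,5R,6S)-4-[4-(benzyloxy)-3-methoxyphenyl]-5-[(tert-butyldimethylsilyloxy)methyl]-6-(3,4-dimethoxyphenyl)oxane-3,4-diol | O[C@H]1CO[C@H](c2ccc(OC)c(OC)c2)[C@@H](CO[Si](C)(C)C(C)(C)C)[C@@]1(O)c1ccc(OCc2ccccc2)c(OC)c1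
F2 | step 8 | 3-O-methanesulfonate of F1 | CS(=O)(=O)O[C@H]1CO[C@H](c2ccc(OC)c(OC)c2)[C@@H](CO[Si](C)(C)C(C)(C)C)[C@@]1(O)c1ccc(OCc2ccccc2)c(OC)c1
F3 | step 8 | [4-(benzyloxy)-3-methoxyphenyl]{4-[(tert-butyldimethylsilyloxy)methyl]-5-(3,4-dimethoxyphenyl)oxolan-3-yl}methanone (C8 epimer as first formed; C8 is erased on enolisation) | O=C(c1ccc(OCc2ccccc2)c(OC)c1)[C@H]1CO[C@H](c2ccc(OC)c(OC)c2)[C@H]1CO[Si](C)(C)C(C)(C)C
F0 | step 10 | none | none
F4 | step 2 | (S)-[2-(3,4-dimethoxyphenyl)-2H-pyran-4-yloxy]trimethylsilane | C[Si](C)(C)OC1=C[C@@H](c2ccc(OC)c(OC)c2)OC=C1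
F0 | step 12 | none | none
A1 | alternative 1 | cis-fused 3-silyloxycyclobutanone on ring B, aryl exo | COc1cc([C@H]2C(=O)[C@@H]3[C@@H](c4ccc(OC)c(OC)c4)OC[C@]23O[Si](C)(C)C(C)(C)C)ccc1O[Si](C)(C)C(C)(C)C
A2 | alternative 1 | (S)-tert-butyl{[5-(3,4-dimethoxyphenyl)-2,5-dihydrofuran-3-yl]oxy}dimethylsilane | CC(C)(C)[Si](C)(C)OC1=C[C@@H](c2ccc(OC)c(OC)c2)OC1
A3 | alternative 1 | [4-(tert-butyldimethylsilyloxy)-3-methoxyphenyl]ketene | COc1cc(C=C=O)ccc1O[Si](C)(C)C(C)(C)C
A4 | alternative 1 | ring A lactone from Baeyer–Villiger oxidation of A1 | COc1cc([C@H]2OC(=O)[C@@H]3[C@@H](c4ccc(OC)c(OC)c4)OC[C@]23O[Si](C)(C)C(C)(C)C)ccc1O[Si](C)(C)C(C)(C)C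
A5 | alternative 2 | ring A tetrahydrofuran with C8 hydroxyl and exocyclic veratrylidene at C8' | COc1cc([C@H]2OC/C(=C/c3ccc(OC)c(OC)c3)[C@]2(O)CO[Si](C)(C)C(C)(C)C)ccc1O[Si](C)(C)C(C)(C)C
A6 | alternative 2 | (R)-1-[4-(tert-butyldimethylsilyloxy)-3-methoxyphenyl]-3-(tert-butyldimethylsilyloxy)-1-(prop-2-yn-1-yloxy)propan-2-one | C#CCO[C@@H](C(=O)CO[Si](C)(C)C(C)(C)C)c1ccc(O[Si](C)(C)C(C)(C)C)c(OC)c1
A7 | alternative 2 | 3,4-dimethoxyphenylboronic acid | COc1ccc(B(O)O)cc1OC
A8 | alternative 3 | cis-fused C8-boryl ring A lactone with ring B complete | COc1cc([C@H]2OC(=O)[C@@H]3[C@@H](c4ccc(OC)c(OC)c4)OC[C@]23B2OC(C)(C)C(C)(C)O2)ccc1OCc1ccccc1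
A9 | alternative 3 | (S)-5-[4-(benzyloxy)-3-methoxyphenyl]-4-(4,4,5,5-tetramethyl-1,3,2-dioxaborolan-2-yl)furan-2(5H)-one | O=C1C=C(B2OC(C)(C)C(C)(C)O2)[C@@H](c2ccc(OCc3ccccc3)c(OC)c2)O1
A10 | alternative 3 | chloro(3,4-dimethoxyphenyl)methyl (trimethylsilyl)methyl ether (racemic) | COc1ccc(C(Cl)OC[Si](C)(C)C)cc1OC
A11 | alternative 3 | 3,4-dimethoxybenzylidene(methylene)oxonium ylide (carbonyl ylide) | COc1ccc(C=[O+][CH2-])cc1OC
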